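**Strategy.** Ring C is disconnected through its two oxygens: the C3 hydroxyl and the C4 carbonyl oxygen are traced to one oxirane across C3–C4, and that oxirane to the cis C3=C4 double bond, conjugated with ring A, of a racemic 2-aryl-2H-chromene. A chiral salen–manganese oxygen-transfer catalyst should epoxidise only the (2S)-flavene, on the face remote from ring B at C2, so a single operation selects C2 and fixes C3 and C4 while leaving the C6 prenyl alkene alone. The precursor is racemic 7,4'-dimethoxy-5,3'-bis(methoxymethoxy)-6-prenylflav-3-ene; carrying O5 as a MOM ether instead of a methyl ether lets one mild acid step free both phenols at the end.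

Key step: step 7

Remark on the chemistry: epoxide 14 is assumed too labile for chromatography and is carried on as a cold, base-washed solution; the flavene enantiomer with the target's spatial arrangement at C2 is (2S), because the CIP ranking at C2 changes once C3 becomes sp3.

**Step 1**
Reactants: 1 2',6'-dihydroxy-4'-methoxyacetophenone
Product: 2 2'-hydroxy-4'-methoxy-6'-(methoxymethoxy)acetophenone
Conditions: MOMCl (1.1 equiv), K2CO3, acetone, 0 °C → rt
Reagents that add atoms: chloromethyl methyl ether (MOMCl), COCCl
Why: Williamson-type O-alkylation of one of two equivalent phenols; after the first alkylation the remaining hydroxyl is locked in a hydrogen bond to the acetyl carbonyl, so monoprotection should be clean and is regiochemically unambiguous by symmetry.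

**Step 2**
Reactants: 2 2'-hydroxy-4'-methoxy-6'-(methoxymethoxy)acetophenone; 3 prenyl bromide
Product: 4 4'-methoxy-2'-(methoxymethoxy)-6'-(prenyloxy)acetophenone
Conditions: K2CO3, DMF, rt → 40 °C
Reagents that add atoms: none
Why: Williamson ether synthesis on the chelated phenoxide with a reactive allylic bromide in a polar aprotic solvent, which favours O- over C-alkylation.

**Step 3**
Reactants: 4 4'-methoxy-2'-(methoxymethoxy)-6'-(prenyloxy)acetophenone
Product: 7 6'-hydroxy-4'-methoxy-2'-(methoxymethoxy)-3'-prenylacetophenone, via ortho-dienone 5 (not isolated), via para-dienone 6 (not isolated)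
Conditions: PhNEt2, 200 °C, Ar, sealed tube
Reagents that add atoms: none
Why: Aromatic Claisen rearrangement followed by a Cope shift (para-Claisen): the first [3,3] shift gives ortho-dienone 5 with a crowded 1,1-dimethylallyl group, which relays by a second [3,3] shift to the free para carbon (6) and enolises, so the prenyl group lands between OMe and OMOM and para to the freed hydroxyl, as a 6-prenylflavonoid requires; aryl MOM ethers tolerate these neutral thermal conditions.

**Step 4**
Reactants: 8 isovanillin
Product: 9 4-methoxy-3-(methoxymethoxy)benzaldehyde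
Conditions: MOMCl (1.2 equiv), K2CO3, acetone, 0 °C → rt
Reagents that add atoms: chloromethyl methyl ether (MOMCl), COCCl
Why: Base-mediated O-alkylation of the only phenol; the aldehyde is inert under these conditions.

**Step 5**
Reactants: 7 6'-hydroxy-4'-methoxy-2'-(methoxymethoxy)-3'-prenylacetophenone; 9 4-methoxy-3-(methoxymethoxy)benzaldehyde
Product: 10 (E)-2'-hydroxy-4,4'-dimethoxy-3,6'-bis(methoxymethoxy)-5'-prenylchalcone
Conditions: KOH, EtOH/H2O, 0 °C → rt; then cold dilute HCl to pH 6
Reagents that add atoms: none
Why: Claisen–Schmidt condensation of the methyl ketone enolate with a non-enolisable aldehyde, with E1cB dehydration giving the (E)-enone; MOM ethers and the prenyl alkene are stable to hydroxide.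

**Step 6**
Reactants: 10 (E)-2'-hydroxy-4,4'-dimethoxy-3,6'-bis(methoxymethoxy)-5'-prenylchalcone
Product: 13 racemic 7,4'-dimethoxy-5,3'-bis(methoxymethoxy)-6-prenylflav-3-ene, via allylic alcohol 11 (not isolated), via ortho-quinone methide 12 (not isolated)
Conditions: NaBH4, THF/EtOH, 0 °C → rt; then AcOH to pH 5, rt; Et3N-deactivated silica
Reagents that add atoms: none
Why: 1,2-Reduction of the 2'-hydroxychalcone carbonyl gives the doubly activated alcohol 11, which on mild acidification loses water to ortho-quinone methide 12 and closes by oxa-6π-electrocyclisation (O1–C2 bond) to the 2H-chromene, a known route from 2'-hydroxychalcones to flav-3-enes; C2 is formed racemic on purpose.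

**Step 7**
Reactants: 13 racemic 7,4'-dimethoxy-5,3'-bis(methoxymethoxy)-6-prenylflav-3-ene
Product: 14 (2R,3S,4S)-3,4-epoxy-7,4'-dimethoxy-5,3'-bis(methoxymethoxy)-6-prenylflavan (2,3-trans; oxirane anti to ring B)
Conditions: (S,S)-N,N'-bis(3,5-di-tert-butylsalicylidene)-1,2-cyclohexanediaminomanganese chloride (5 mol %), NMO (5 equiv), mCPBA (0.5 equiv), CH2Cl2, −78 °C; cold 1 M NaOH wash, dry over K2CO3, use at once as a cold solution
Reagents that add atoms: meta-chloroperoxybenzoic acid (mCPBA), OOC(=O)c1cccc(Cl)c1
Why: The peracid/N-oxide pair converts the chloromanganese salen complex into a pentavalent oxomanganese species that meets the cis C3=C4 alkene side-on and transfers oxygen stepwise, C3–O first and then collapse of the ring-A-stabilised C4 radical onto the same oxygen; the closest known reaction is the Jacobsen–Katsuki epoxidation of 2H-chromenes, including kinetic resolution of racemic 2-substituted chromenes. The oxirane is closed by this [2+1] oxygen-atom transfer and is necessarily cis-fused to ring C. C3 and C4 are controlled by the (S,S)-diamine backbone and tert-butyl groups of the ligand, which by analogy with 2,2-dimethylchromenes should expose the alkene face leading to the (3S,4S)-oxirane. C2 is not created but selected: only in the (2S)-flavene is that face also the one anti to ring B, so this enantiomer should react faster and the (2R)-flavene should remain at about half conversion. Chemoselectivity over the C6 prenyl group rests on the catalyst's preference for conjugated cis-disubstituted alkenes over isolated trisubstituted ones and on NMO suppressing uncatalysed peracid epoxidation at −78 °C. The product is kept cold and basic because O1, O5 and O7 make its C4–O bond very easy to ionise.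

**Step 8**
Reactants: 14 (2R,3S,4S)-3,4-epoxy-7,4'-dimethoxy-5,3'-bis(methoxymethoxy)-6-prenylflavan
Product: 16 (2R,3R)-3-hydroxy-7,4'-dimethoxy-5,3'-bis(methoxymethoxy)-6-prenylflavanone, via alkoxysulfonium salt 15 (not isolated)
Conditions: DMSO (10 equiv), (±)-camphor-10-sulfonic acid (1.05 equiv), CH2Cl2, −40 → 0 °C; then Et3N (3 equiv), 0 °C → rt
Reagents that add atoms: dimethyl sulfoxide, CS(C)=O
Why: Proton-assisted opening at C4, the only carbon whose cation is stabilised by ring A, lets DMSO add through oxygen to give 15 with the C3–O bond untouched, and triethylamine then forms the sulfur ylide, which removes H-4 and expels dimethyl sulfide (DMSO oxidation of an epoxide to an α-hydroxy ketone with Kornblum-type collapse), so C2 and C3 keep their configuration.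

**Step 9**
Reactants: 16 (2R,3R)-3-hydroxy-7,4'-dimethoxy-5,3'-bis(methoxymethoxy)-6-prenylflavanone
Product: 17 (2R,3R)-3,5,3'-trihydroxy-7,4'-dimethoxy-6-prenylflavanone (CNP0146895.1)
Conditions: 3 M aq. HCl/MeOH (1:5), 40 °C, stopped at full conversion
Reagents that add atoms: none
Why: Acid-catalysed acetal exchange removes both MOM groups as dimethoxymethane, the freed 5-OH is tied up in a hydrogen bond to C4=O so addition to the C6 prenyl alkene should be slow at this temperature, and the 2,3-trans dihydroflavonol is the stable diastereomer, so neither stereocentre should change.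

**Compound list**
1 | 1-(2,6-dihydroxy-4-methoxyphenyl)ethan-1-one | CC(=O)c1c(O)cc(OC)cc1O | starting material
2 | 1-[2-hydroxy-4-methoxy-6-(methoxymethoxy)phenyl]ethan-1-one | CC(=O)c1c(O)cc(OC)cc1OCOC | intermediate
3 | prenyl bromide (1-bromo-3-methylbut-2-ene) | CC(C)=CCBr | starting material
4 | 1-[4-methoxy-2-(methoxymethoxy)-6-(3-methylbut-2-enyloxy)phenyl]ethan-1-one | CC(=O)c1c(OCC=C(C)C)cc(OC)cc1OCOC | intermediate
5 | 2-acetyl-5-methoxy-3-(methoxymethoxy)-6-(2-methylbut-3-en-2-yl)cyclohexa-2,4-dien-1-one (ortho-dienone, racemic) | CC(=O)C1=C(OCOC)C=C(OC)C(C(C)(C)C=C)C1=O | intermediate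
6 | 2-acetyl-5-methoxy-3-(methoxymethoxy)-4-(3-methylbut-2-enyl)cyclohexa-2,5-dien-1-one (para-dienone, racemic) | CC(=O)C1=C(OCOC)C(CC=C(C)C)C(OC)=CC1=O | intermediate
7 | 1-[6-hydroxy-4-methoxy-2-(methoxymethoxy)-3-(3-methylbut-2-enyl)phenyl]ethan-1-one | CC(=O)c1c(O)cc(OC)c(CC=C(C)C)c1OCOC | intermediate
8 | isovanillin (3-hydroxy-4-methoxybenzaldehyde) | COc1ccc(C=O)cc1O | starting material
9 | 4-methoxy-3-(methoxymethoxy)benzaldehyde | COCOc1cc(C=O)ccc1OC | intermediate
10 | (E)-1-[6-hydroxy-4-methoxy-2-(methoxymethoxy)-3-(3-methylbut-2-enyl)phenyl]-3-[4-methoxy-3-(methoxymethoxy)phenyl]prop-2-en-1-one | COCOc1cc(/C=C/C(=O)c2c(O)cc(OC)c(CC=C(C)C)c2OCOC)ccc1OC | intermediate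
11 | (E)-1-[6-hydroxy-4-methoxy-2-(methoxymethoxy)-3-(3-methylbut-2-enyl)phenyl]-3-[4-methoxy-3-(methoxymethoxy)phenyl]prop-2-en-1-ol (racemic) | COCOc1cc(/C=C/C(O)c2c(O)cc(OC)c(CC=C(C)C)c2OCOC)ccc1OC | intermediate
12 | 6-{3-[4-methoxy-3-(methoxymethoxy)phenyl]prop-2-enylidene}-3-methoxy-5-(methoxymethoxy)-4-(3-methylbut-2-enyl)cyclohexa-2,4-dien-1-one (ortho-quinone methide) | O=C1C=C(OC)C(CC=C(C)C)=C(OCOC)C1=CC=Cc1ccc(OC)c(OCOC)c1 | intermediate
13 | racemic 7-methoxy-2-[4-methoxy-3-(methoxymethoxy)phenyl]-5-(methoxymethoxy)-6-(3-methylbut-2-enyl)-2H-chromene | COc1ccc(C2C=Cc3c(OCOC)c(CC=C(C)C)c(OC)cc3O2)cc1OCOC | intermediate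
14 | (2R,3S,4S)-3,4-epoxy-7-methoxy-2-[4-methoxy-3-(methoxymethoxy)phenyl]-5-(methoxymethoxy)-6-(3-methylbut-2-enyl)chromane (flavan numbering; oxirane trans to the C2 aryl group) | COc1ccc([C@H]2Oc3cc(OC)c(CC=C(C)C)c(OCOC)c3[C@@H]4O[C@H]24)cc1OCOC | intermediate
15 | dimethyl{[(2R,3R)-3-hydroxy-7-methoxy-2-[4-methoxy-3-(methoxymethoxy)phenyl]-5-(methoxymethoxy)-6-(3-methylbut-2-enyl)chroman-4-yl]oxy}sulfonium camphor-10-sulfonate (C4 epimers) | COc1ccc([C@H]2Oc3cc(OC)c(CC=C(C)C)c(OCOC)c3C(O[S+](C)C)[C@@H]2O)cc1OCOC.CC1(C)C2CCC1(CS(=O)(=O)[O-])C(=O)C2 | intermediate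
16 | (2R,3R)-3-hydroxy-7-methoxy-2-[4-methoxy-3-(methoxymethoxy)phenyl]-5-(methoxymethoxy)-6-(3-methylbut-2-enyl)chroman-4-one | COc1ccc([C@H]2Oc3cc(OC)c(CC=C(C)C)c(OCOC)c3C(=O)[C@@H]2O)cc1OCOC | intermediate
17 | (2R,3R)-3,5-dihydroxy-2-(3-hydroxy-4-methoxyphenyl)-7-methoxy-6-(3-methylbut-2-enyl)chroman-4-one | COc1ccc([C@H]2Oc3cc(OC)c(CC=C(C)C)c(O)c3C(=O)[C@@H]2O)cc1O | target

**Step count and risks**
Total steps: 9. Longest linear sequence: 8 steps (1 → 2 → 4 → 7 → 10 → 13 → 14 → 16 → 17); step 4 is the one-step side branch.

Steps most likely to fail: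

1. Step 7. The rate difference between the two flavene enantiomers may be too small, and oxygen transfer syn to ring B may leak through, so the oxirane could form with poor enantiomeric and diastereomeric purity. Fallback, from 13 back to 16: stereocontrol is moved from the oxygen transfer to a separation. All of 13 is epoxidised with the racemic form of the same salen manganese chloride catalyst (mCPBA 1.1 equiv, NMO, CH2Cl2, −78 °C). Each catalyst enantiomer should take its matched flavene enantiomer anti to ring B, giving the racemic 2,3-trans-flavan 3,4-epoxide F1. Treatment as in step 8 should give the racemic trans-3-hydroxyflavanone F2. Its enantiomers are separated by preparative chromatography on a chiral stationary phase (cellulose tris(3,5-dimethylphenylcarbamate)), and the (2R,3R) fraction is 16.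

2. Step 8. Acid may trigger a Meinwald-type 1,2-hydride shift of the oxirane to the flavan-3-one, adventitious water may capture the C4 cation, and the unreacted flavene carried along may oligomerise under acid. Fallback, from 14 back to 16: the cold epoxide solution is hydrolysed in THF/water at pH 7 (phosphate buffer, 0 °C → rt) to the (2R,3S)-flavan-3,4-diol F3 as C4 epimers. This diol is stable enough to be freed from the flavene by chromatography. Activated MnO2 in CH2Cl2 at rt should then oxidise only the benzylic, ring-A-activated C4 hydroxyl, giving 16 with C3 untouched.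

3. Step 6. Conjugate reduction of the enone may compete, leading on to the saturated alcohol and flavan, and the electron-rich flavene may dimerise during acidic cyclodehydration. Fallback, from 10 back to 13: 10 is isomerised by intramolecular oxa-Michael addition (NaOAc, EtOH, reflux) to the racemic flavanone F4. Its isolated ketone, which has no 1,4-pathway, is reduced (NaBH4, MeOH/THF, 0 °C) to the racemic flavan-4-ol F5. Dehydration under basic conditions (MsCl, Et3N, CH2Cl2, 0 °C → rt), through the transient benzylic mesylate, should give 13 without exposure to acid.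

**Further compounds**
F1 | step 7 | racemic 2,3-trans-3,4-epoxy-7,4'-dimethoxy-5,3'-bis(methoxymethoxy)-6-prenylflavan (14 and its mirror image) | COc1ccc([C@H]2Oc3cc(OC)c(CC=C(C)C)c(OCOC)c3[C@@H]4O[C@H]24)cc1OCOC.COc1ccc([C@@H]2Oc3cc(OC)c(CC=C(C)C)c(OCOC)c3[C@H]4O[C@@H]24)cc1OCOC
F2 | step 7 | racemic trans-3-hydroxy-7,4'-dimethoxy-5,3'-bis(methoxymethoxy)-6-prenylflavanone (16 and its mirror image) | COc1ccc([C@H]2Oc3cc(OC)c(CC=C(C)C)c(OCOC)c3C(=O)[C@@H]2O)cc1OCOC.COc1ccc([C@@H]2Oc3cc(OC)c(CC=C(C)C)c(OCOC)c3C(=O)[C@H]2O)cc1OCOC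
F3 | step 8 | (2R,3S)-7,4'-dimethoxy-5,3'-bis(methoxymethoxy)-6-prenylflavan-3,4-diol (C4 epimers) | COc1ccc([C@H]2Oc3cc(OC)c(CC=C(C)C)c(OCOC)c3C(O)[C@@H]2O)cc1OCOC
F4 | step 6 | racemic 7,4'-dimethoxy-5,3'-bis(methoxymethoxy)-6-prenylflavanone | COc1ccc(C2CC(=O)c3c(OCOC)c(CC=C(C)C)c(OC)cc3O2)cc1OCOC
F5 | step 6 | racemic 7,4'-dimethoxy-5,3'-bis(methoxymethoxy)-6-prenylflavan-4-ol | COc1ccc(C2CC(O)c3c(OCOC)c(CC=C(C)C)c(OC)cc3O2)cc1OCOC
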